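Beta is the flask you have to decide about, so the question at the board is this: can the next run keep this charge and this reading time, or must something change?

| setting | beta | gamma | flask |
|---|---|---|---|
| substrate | 0.80 M (in portions, 2) | 0.40 M (in portions, 2) | 0.80 M (in portions, 2) |
| gas | 140 mM (held) | 140 mM (held) | 140 mM (held) |
| remark | the very flask that is asked about, followed so far; portions every 1.5 min | run made earlier; portions every 1.5 min | the portions of substrate follow each other after 1.5 min, the first at the start |
| time |  |  | 6.0 h |

- beta (time / min: target / %): 12.0: 6.2; 25.0: 27.2; 40.0: 52.0; 50.0: 66.7; 60.0: 78.2; 80.0: 92.0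
- gamma (time / h: target / %): 1.00: 82.5; 2.00: 99.4; 3.00: 100.2; 4.00: 99.2; 5.00: 100.4; 6.00: 100.3

(standard deviation of a reading: 0.5 percentage points)

* which holds at 6.0 h: what has brought the reaction to rest, or that it has not come to rest (forward and back rates have come level / all of the substrate has reacted / it is still moving)
* target at 6.0 h, in percent of the substrate charged

- the numbers in the tables scatter by 0.5 percentage points (one standard deviation)
- at the start none of the gas is in solution
- the reaction counts as stopped when no species that holds the substrate changes by six tenths of a point or more over the second half of the time

Take the gap, the share of the charge not yet target. Between 60.0 min and 80.0 min in beta it falls from 21.8% to 8.00%. My own reckoning treats this tail as one first-order decay and integrates it, with T the last reading of beta: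

d[gap]/dt = −k[gap], so [gap](t) = [gap](T) · exp(−k(t − T))

k = ln(21.8% / 8.00%) / 20.0 min = 3.01 h⁻¹

Call k the tail constant, the rate at which the gap decays late in beta; it is a reading and carries the scatter of its two points. Up to 6.0 h the exponent reaches 14.0, so:

[gap] at 6.0 h = <0.001%, against a scatter of 0.5 percentage points

Gamma, with half the charge, reads 99.4% at 2.00 h and 100.3% at 6.00 h, so target formed there stays. My decision: charge the same, change nothing, read at 6.0 h.

The forecast gives 100% and all of the substrate has reacted: “At about 3 per h, the remaining 8% is gone within roughly 2 h.”

The flask gives 100%, and its state at that time is: all of the substrate has reacted. The substrate, the limiting reagent, stands at 0% at that time, while partner stands at 0.118 M. The tail constant puts the gap at 3.00 h at 0.0532%, which is what it leaves to move in the second half of the time; the flask moved 0.009 points.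

    substrate ⇌ open intermediate (K = 1.33, k = 0.00145 s⁻¹)
    partner → second intermediate (k = 0.00401 s⁻¹)
    open intermediate + second intermediate → target (k = 0.00169 M⁻¹ s⁻¹)
    gas ⇌ partner, rate k4*(csat - [partner]) (kL = 0.0221 s⁻¹)
    partner → decomposition product (k = 8.26 × 10⁻⁶ s⁻¹)

On a neighbour, the same flask read at 1.5 h, the tail constant leaves a gap of 4.85%, so target 95.2%. The computed neighbour gives 95.5%.

The runs were generated by integration for substances that don't exist; scatter was added.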